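**Plan**
1. Cuts: (a) the bond between the decalin sp2 carbon C1 and the first side-chain CH2; (b) the bond from the diene terminus to butenolide C4, with the 1Z alkene drawn back to an alkyne; (c) the 3E trisubstituted alkene, drawn back to a Wittig reaction of a γ-lactone ylide.
2. Ring half: (+)-sclareolide (rings A and B ready-made) loses two carbons by alkoxy-radical fragmentation, elimination and ozonolysis to give the C1 ketone. Its carbonyl lies between the quaternary C8a (no hydrogen) and the methyl-bearing C2, so it enolizes in one direction only and gives a single tetrasubstituted C1=C2 enol triflate.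
3. Chain half: a temporary γ-lactone ring carries the future CH2OH carbon (as C=O) and the future zinc-bearing CH2 (as O–CH2) on the ylide carbon; the Wittig alkene is E, and the ring is then opened to an iodo ester.
4. Union: the alkylzinc from the iodo ester is coupled with the enol triflate, joining the C14 and C11 pieces and fixing the ring alkene in one event. Ester reduction, alkyne release, Sonogashira coupling with 4-bromofuranone and syn semi-reduction complete the chain.
5. Stereochemistry: 4aS and 8aS come unchanged from sclareolide; 3E from the stabilized-ylide Wittig on the lactone; 1Z from syn delivery of hydrogen to the alkyne.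

Key step: step 10

Remark: ring positions follow the octahydronaphthalene numbering of the target (C1 side-chain carbon, C2 vinylic-methyl carbon, C8a angular-methyl carbon). Ketone 7 is carried as a mixture of C2 epimers because C2 becomes sp2 in step 6.

**Step 1**
Reactants: 1 (+)-sclareolide
Product: 2 (3aR,5aS,9aS,9bR)-3a,6,6,9a-tetramethyldodecahydronaphtho[2,1-b]furan-2-ol (anomer mixture)
Conditions: iBu2AlH (DIBAL-H), CH2Cl2, −78 °C; Rochelle salt work-up
Reagents that add atoms: none
Why: Partial reduction of a γ-lactone by DIBAL-H at low temperature should stop at the lactol, and no stereocentre of the decalin is touched.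

**Step 2**
Reactants: 2 sclareolide lactol
Product: 3 (1R,2R,4aS,8aS)-1-(iodomethyl)-2,5,5,8a-tetramethyldecahydronaphthalen-2-yl formate
Conditions: PhI(OAc)2, I2, CH2Cl2, visible light, rt
Reagents that add atoms: iodine, II
Why: Suárez alkoxy-radical β-fragmentation: the anomeric alkoxy radical cleaves the adjacent C–C bond, leaving the former lactol carbon as a formate on the tertiary oxygen and a primary radical that is trapped by iodine.

**Step 3**
Reactants: 3 iodo formate
Product: 4 (2R,4aS,8aS)-2,5,5,8a-tetramethyl-1-methylidenedecahydronaphthalen-2-yl formate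
Conditions: AgF, pyridine, rt, dark
Reagents that add atoms: none
Why: Silver-assisted E2 dehydroiodination; the only β-hydrogen is on C1, so the exocyclic methylidene alkene is the only possible elimination product and the tertiary formate stays in place.

**Step 4**
Reactants: 4 methylidene formate
Product: 6 (2R,4aS,8aS)-2,5,5,8a-tetramethyl-1-oxodecahydronaphthalen-2-yl formate, via secondary ozonide 5 (not isolated)
Conditions: O3, CH2Cl2, −78 °C; then Me2S, −78 °C → rt
Reagents that add atoms: ozone, [O-][O+]=O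
Why: Ozonolysis of the 1,1-disubstituted exocyclic alkene with reductive work-up removes the methylidene carbon as formaldehyde and leaves the C1 ketone; the formate and the saturated skeleton are inert to ozone.

**Step 5**
Reactants: 6 α-formyloxy ketone
Product: 7 (4aS,8aS)-2,5,5,8a-tetramethyloctahydronaphthalen-1(2H)-one (C2 epimer mixture)
Conditions: SmI2, THF/MeOH, −78 °C
Reagents that add atoms: none
Why: SmI2 reductive cleavage of an α-acyloxy ketone: the ketyl expels formate and the resulting enolate is protonated by methanol; the C2 configuration formed here is of no consequence.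

**Step 6**
Reactants: 7 ketone
Product: 9 (4aS,8aS)-2,5,5,8a-tetramethyl-3,4,4a,5,6,7,8,8a-octahydronaphthalen-1-yl trifluoromethanesulfonate, via potassium enolate 8 (not isolated)
Conditions: KN(SiMe3)2, THF, −78 → 0 °C; then PhNTf2, −78 °C → rt
Reagents that add atoms: N-phenylbis(trifluoromethanesulfonimide), FC(F)(F)S(=O)(=O)N(c1ccccc1)S(=O)(=O)C(F)(F)F
Why: Enol triflate formation by O-sulfonylation of the enolate; C8a is quaternary, so deprotonation can occur only at C2–H and a single tetrasubstituted C1=C2 enol triflate should result.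

**Step 7**
Reactants: 10 3-(triphenyl-λ5-phosphanylidene)oxolan-2-one [α-(triphenylphosphoranylidene)-γ-butyrolactone]; 11 3-[tri(propan-2-yl)silyl]prop-2-ynal
Product: 12 (3E)-3-{3-[tri(propan-2-yl)silyl]prop-2-yn-1-ylidene}oxolan-2-one
Conditions: CH2Cl2, 0 °C → rt
Reagents that add atoms: none
Why: Wittig olefination with a carbonyl-stabilized ylide should give the E-alkylidene lactone (alkynyl group trans to the lactone carbonyl), which fixes the geometry of the future trisubstituted alkene.

**Step 8**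
Reactants: 12 alkylidene lactone
Product: 14 methyl (2E)-2-(2-hydroxyethyl)-5-[tri(propan-2-yl)silyl]pent-2-en-4-ynoate, via lithium hydroxy carboxylate 13 (not isolated)
Conditions: LiOH·H2O (1.05 equiv), THF/H2O, 0 °C; evaporate; then MeI, DMF, rt
Reagents that add atoms: lithium hydroxide, [Li+].[OH-]; iodomethane, CI
Why: Lactone saponification followed by SN2 O-alkylation of the carboxylate opens the temporary ring without touching the alkene geometry; the triisopropylsilyl alkyne is stable to hydroxide.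

**Step 9**
Reactants: 14 hydroxy ester
Product: 15 methyl (2E)-2-(2-iodoethyl)-5-[tri(propan-2-yl)silyl]pent-2-en-4-ynoate
Conditions: I2, PPh3, imidazole, CH2Cl2, 0 °C
Reagents that add atoms: iodine, II
Why: Appel iodination replaces the primary hydroxyl by iodide through SN2 displacement of the alkoxyphosphonium under near-neutral conditions, so relactonization and alkene isomerization should not compete.

**Step 10**
Reactants: 15 iodo ester; 9 enol triflate
Product: 17 methyl (2E)-2-{2-[(4aS,8aS)-2,5,5,8a-tetramethyl-3,4,4a,5,6,7,8,8a-octahydronaphthalen-1-yl]ethyl}-5-[tri(propan-2-yl)silyl]pent-2-en-4-ynoate, via alkylzinc iodide 16 (not isolated)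
Conditions: Zn dust (activated with BrCH2CH2Br/Me3SiCl), LiCl, THF, 35 °C; then 9, Pd(OAc)2 (5 mol %), SPhos (10 mol %), THF/NMP, 50 °C
Reagents that add atoms: none
Why: Zinc inserts into the primary C–I bond of 15 to give alkylzinc iodide 16; zerovalent palladium formed from Pd(OAc)2/SPhos adds oxidatively into the C1–OTf bond of 9, the alkyl group passes from zinc to palladium, and reductive elimination forms the C1–CH2 bond. The closest known reaction type is the Negishi alkyl–alkenyl coupling of cyclic enol triflates with ester-bearing primary alkylzinc halides; hindered 2,6,6-trisubstituted cyclohexenyl triflates are established partners in palladium cross-couplings. No ring is closed and no stereocentre is formed; C4a and C8a are spectators. The step needs site fidelity of the ring alkene, secured because the triflate marks C1 of a C1=C2 bond that cannot migrate toward the quaternary C8a; it needs chemoselectivity, secured by the low basicity and nucleophilicity of the C–Zn bond toward the methyl ester, the enoate and the silyl-capped alkyne; and it needs reductive elimination to outrun β-hydride elimination of the alkylpalladium, for which the bulky biarylphosphine is chosen. The E geometry of the enoate is not at risk because the reacting carbon is two bonds away and no base is present.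

**Step 11**
Reactants: 17 coupled ester
Product: 18 (2E)-2-{2-[(4aS,8aS)-2,5,5,8a-tetramethyl-3,4,4a,5,6,7,8,8a-octahydronaphthalen-1-yl]ethyl}-5-[tri(propan-2-yl)silyl]pent-2-en-4-yn-1-ol
Conditions: iBu2AlH (2.5 equiv), CH2Cl2, −78 °C
Reagents that add atoms: none
Why: DIBAL-H reduces the conjugated methyl ester by 1,2-hydride addition to the primary allylic alcohol; the silyl alkyne and the tri- and tetrasubstituted alkenes are inert.

**Step 12**
Reactants: 18 silyl enynol
Product: 19 (2E)-2-{2-[(4aS,8aS)-2,5,5,8a-tetramethyl-3,4,4a,5,6,7,8,8a-octahydronaphthalen-1-yl]ethyl}pent-2-en-4-yn-1-ol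
Conditions: Bu4NF, THF, 0 °C → rt
Reagents that add atoms: none
Why: Fluoride-mediated protodesilylation of the alkynylsilane, driven by Si–F bond formation, frees the terminal alkyne; the free allylic alcohol is tolerated.

**Step 13**
Reactants: 19 terminal enynol; 20 4-bromofuran-2(5H)-one
Product: 21 4-[(3E)-4-(hydroxymethyl)-6-[(4aS,8aS)-2,5,5,8a-tetramethyl-3,4,4a,5,6,7,8,8a-octahydronaphthalen-1-yl]hex-3-en-1-yn-1-yl]furan-2(5H)-one
Conditions: PdCl2(PPh3)2 (5 mol %), CuI (10 mol %), Et3N, THF (degassed), rt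
Reagents that add atoms: none
Why: Sonogashira coupling: zerovalent palladium inserts into the C–Br bond of the β-bromobutenolide and couples with the copper acetylide of 19; a tertiary amine is used so that addition–elimination at the bromobutenolide is avoided.

**Step 14**
Reactants: 21 dienyne butenolide
Product: 22 4-[(1Z,3E)-4-(hydroxymethyl)-6-[(4aS,8aS)-2,5,5,8a-tetramethyl-3,4,4a,5,6,7,8,8a-octahydronaphthalen-1-yl]hexa-1,3-dien-1-yl]furan-2(5H)-one (target)
Conditions: Zn dust activated with Cu(OAc)2 and AgNO3, MeOH/H2O, rt, dark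
Reagents that add atoms: none
Why: Boland-type zinc semi-reduction delivers two hydrogens syn to the conjugated alkyne and should give the Z alkene, being selective for the activated triple bond over the butenolide and the tri- and tetrasubstituted alkenes.

**Compound list**
1 | (+)-sclareolide, (3aR,5aS,9aS,9bR)-3a,6,6,9a-tetramethyldecahydronaphtho[2,1-b]furan-2(1H)-one | C[C@@]12CC[C@H]3C(C)(C)CCC[C@]3(C)[C@H]1CC(=O)O2 | starting material
2 | (3aR,5aS,9aS,9bR)-3a,6,6,9a-tetramethyldodecahydronaphtho[2,1-b]furan-2-ol | C[C@@]12CC[C@H]3C(C)(C)CCC[C@]3(C)[C@H]1CC(O)O2 | intermediate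
3 | (1R,2R,4aS,8aS)-1-(iodomethyl)-2,5,5,8a-tetramethyldecahydronaphthalen-2-yl formate | C[C@@]1(OC=O)CC[C@H]2C(C)(C)CCC[C@]2(C)[C@H]1CI | intermediate
4 | (2R,4aS,8aS)-2,5,5,8a-tetramethyl-1-methylidenedecahydronaphthalen-2-yl formate | C[C@@]1(OC=O)CC[C@H]2C(C)(C)CCC[C@]2(C)C1=C | intermediate
5 | secondary ozonide of 4, (2'R,4a'S,8a'S)-2',5',5',8a'-tetramethyloctahydro-2'H-spiro[[1,2,4]trioxolane-3,1'-naphthalen]-2'-yl formate | C[C@@]1(OC=O)CC[C@H]2C(C)(C)CCC[C@]2(C)C13OCOO3 | intermediate
6 | (2R,4aS,8aS)-2,5,5,8a-tetramethyl-1-oxodecahydronaphthalen-2-yl formate | C[C@@]1(OC=O)CC[C@H]2C(C)(C)CCC[C@]2(C)C1=O | intermediate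
7 | (4aS,8aS)-2,5,5,8a-tetramethyloctahydronaphthalen-1(2H)-one (C2 epimers) | CC1CC[C@H]2C(C)(C)CCC[C@]2(C)C1=O | intermediate
8 | potassium (4aS,8aS)-2,5,5,8a-tetramethyl-3,4,4a,5,6,7,8,8a-octahydronaphthalen-1-olate | CC1=C([O-])[C@@]2(C)CCCC(C)(C)[C@@H]2CC1.[K+] | intermediate
9 | (4aS,8aS)-2,5,5,8a-tetramethyl-3,4,4a,5,6,7,8,8a-octahydronaphthalen-1-yl trifluoromethanesulfonate | CC1=C(OS(=O)(=O)C(F)(F)F)[C@@]2(C)CCCC(C)(C)[C@@H]2CC1 | intermediate
10 | 3-(triphenyl-λ5-phosphanylidene)oxolan-2-one | O=C1OCCC1=P(c1ccccc1)(c1ccccc1)c1ccccc1 | starting material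
11 | 3-[tri(propan-2-yl)silyl]prop-2-ynal | CC(C)[Si](C#CC=O)(C(C)C)C(C)C | starting material
12 | (3E)-3-{3-[tri(propan-2-yl)silyl]prop-2-yn-1-ylidene}oxolan-2-one | CC(C)[Si](C#C/C=C1\CCOC1=O)(C(C)C)C(C)C | intermediate
13 | lithium (2E)-2-(2-hydroxyethyl)-5-[tri(propan-2-yl)silyl]pent-2-en-4-ynoate | [Li+].[O-]C(=O)/C(CCO)=C/C#C[Si](C(C)C)(C(C)C)C(C)C | intermediate
14 | methyl (2E)-2-(2-hydroxyethyl)-5-[tri(propan-2-yl)silyl]pent-2-en-4-ynoate | COC(=O)/C(CCO)=C/C#C[Si](C(C)C)(C(C)C)C(C)C | intermediate
15 | methyl (2E)-2-(2-iodoethyl)-5-[tri(propan-2-yl)silyl]pent-2-en-4-ynoate | COC(=O)/C(CCI)=C/C#C[Si](C(C)C)(C(C)C)C(C)C | intermediate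
16 | {(3E)-3-(methoxycarbonyl)-6-[tri(propan-2-yl)silyl]hex-3-en-5-yn-1-yl}zinc iodide | COC(=O)/C(CC[Zn]I)=C/C#C[Si](C(C)C)(C(C)C)C(C)C | intermediate
17 | methyl (2E)-2-{2-[(4aS,8aS)-2,5,5,8a-tetramethyl-3,4,4a,5,6,7,8,8a-octahydronaphthalen-1-yl]ethyl}-5-[tri(propan-2-yl)silyl]pent-2-en-4-ynoate | CC1=C(CC/C(=C\C#C[Si](C(C)C)(C(C)C)C(C)C)C(=O)OC)[C@@]2(C)CCCC(C)(C)[C@@H]2CC1 | intermediate
18 | (2E)-2-{2-[(4aS,8aS)-2,5,5,8a-tetramethyl-3,4,4a,5,6,7,8,8a-octahydronaphthalen-1-yl]ethyl}-5-[tri(propan-2-yl)silyl]pent-2-en-4-yn-1-ol | CC1=C(CC/C(=C\C#C[Si](C(C)C)(C(C)C)C(C)C)CO)[C@@]2(C)CCCC(C)(C)[C@@H]2CC1 | intermediate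
19 | (2E)-2-{2-[(4aS,8aS)-2,5,5,8a-tetramethyl-3,4,4a,5,6,7,8,8a-octahydronaphthalen-1-yl]ethyl}pent-2-en-4-yn-1-ol | CC1=C(CC/C(=C\C#C)CO)[C@@]2(C)CCCC(C)(C)[C@@H]2CC1 | intermediate
20 | 4-bromofuran-2(5H)-one | BrC1=CC(=O)OC1 | starting material
21 | 4-[(3E)-4-(hydroxymethyl)-6-[(4aS,8aS)-2,5,5,8a-tetramethyl-3,4,4a,5,6,7,8,8a-octahydronaphthalen-1-yl]hex-3-en-1-yn-1-yl]furan-2(5H)-one | CC1=C(CC/C(=C\C#CC2=CC(=O)OC2)CO)[C@@]2(C)CCCC(C)(C)[C@@H]2CC1 | intermediate
22 | 4-[(1Z,3E)-4-(hydroxymethyl)-6-[(4aS,8aS)-2,5,5,8a-tetramethyl-3,4,4a,5,6,7,8,8a-octahydronaphthalen-1-yl]hexa-1,3-dien-1-yl]furan-2(5H)-one | CC1=C(CC/C(=C\C=C/C2=CC(=O)OC2)CO)[C@@]2(C)CCCC(C)(C)[C@@H]2CC1 | target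

**Route length**
Total step count: 14. Longest linear sequence: 11 steps (steps 1–6, then 10–14); the side-chain branch (steps 7–9) joins at step 10.

**Steps most likely to fail**

Step 10. Oxidative addition and transmetalation at the tetrasubstituted triflate, which sits next to a quaternary carbon, may be slow enough that protodezincation or β-hydride elimination of the alkyl partner takes over. The fallback sets out from 9 and returns at 17. The hindered triflate is first coupled with the smallest partner, tributyl(vinyl)stannane (Stille coupling, Pd(PPh3)4, LiCl, THF, reflux), to give (4aS,8aS)-1-ethenyl-2,5,5,8a-tetramethyl-3,4,4a,5,6,7,8,8a-octahydronaphthalene F1. 9-Borabicyclo[3.3.1]nonane then adds to the terminal vinyl carbon to give 9-{2-[(4aS,8aS)-2,5,5,8a-tetramethyl-3,4,4a,5,6,7,8,8a-octahydronaphthalen-1-yl]ethyl}-9-borabicyclo[3.3.1]nonane F2. Separately, 11 is olefinated with methyl iodo(triphenyl-λ5-phosphanylidene)acetate F3, made in the flask from methyl (triphenylphosphoranylidene)acetate, N-iodosuccinimide and K2CO3, to give methyl (2Z)-2-iodo-5-[tri(propan-2-yl)silyl]pent-2-en-4-ynoate F4. B-alkyl Suzuki–Miyaura coupling of F2 with F4 (PdCl2(dppf), AsPh3, Cs2CO3, DMF/THF/H2O, rt) goes with retention at the iodoalkene and should give 17. The sp2–sp3 union is thereby moved to the unhindered side-chain carbon.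

Step 14. The semi-reduction may over-reduce, or the newly formed cis-triene may isomerize or undergo electrocyclization on the metal surface. The fallback sets out from 19 and returns at 22, and fixes the cis alkene before the butenolide is attached. 19 is iodinated at the alkyne terminus (N-iodosuccinimide, AgNO3 cat., acetone) to (2E)-5-iodo-2-{2-[(4aS,8aS)-2,5,5,8a-tetramethyl-3,4,4a,5,6,7,8,8a-octahydronaphthalen-1-yl]ethyl}pent-2-en-4-yn-1-ol F5. Diimide from 2-nitrobenzenesulfonylhydrazide and Et3N reduces the iodoalkyne syn to (2E,4Z)-5-iodo-2-{2-[(4aS,8aS)-2,5,5,8a-tetramethyl-3,4,4a,5,6,7,8,8a-octahydronaphthalen-1-yl]ethyl}penta-2,4-dien-1-ol F6. 20 is converted with (Bu3Sn)2 and Pd(PPh3)4 into 4-(tributylstannyl)furan-2(5H)-one F7. Stille coupling of F6 with F7 (Pd2(dba)3, AsPh3, CuI, DMF, rt) proceeds with retention and should give 22.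

Step 8. The γ-hydroxy ester may close back to the lactone during methylation or work-up. The fallback sets out from 12 and returns at 15, and never passes through a free hydroxy ester. Alkyl–oxygen cleavage of the lactone with iodotrimethylsilane (CH2Cl2, rt to 40 °C) gives trimethylsilyl (2E)-2-(2-iodoethyl)-5-[tri(propan-2-yl)silyl]pent-2-en-4-ynoate F8. Methanol added to the same flask, with the acid generated in situ, converts it into 15, so 14 and step 9 are bypassed.

**Further compounds**
F1 | step 10 | (4aS,8aS)-1-ethenyl-2,5,5,8a-tetramethyl-3,4,4a,5,6,7,8,8a-octahydronaphthalene | CC1=C(C=C)[C@@]2(C)CCCC(C)(C)[C@@H]2CC1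
F2 | step 10 | 9-{2-[(4aS,8aS)-2,5,5,8a-tetramethyl-3,4,4a,5,6,7,8,8a-octahydronaphthalen-1-yl]ethyl}-9-borabicyclo[3.3.1]nonane | CC1=C(CCB2C3CCCC2CCC3)[C@@]2(C)CCCC(C)(C)[C@@H]2CC1
F3 | step 10 | methyl iodo(triphenyl-λ5-phosphanylidene)acetate | COC(=O)C(I)=P(c1ccccc1)(c1ccccc1)c1ccccc1
F4 | step 10 | methyl (2Z)-2-iodo-5-[tri(propan-2-yl)silyl]pent-2-en-4-ynoate | COC(=O)/C(I)=C/C#C[Si](C(C)C)(C(C)C)C(C)C
F5 | step 14 | (2E)-5-iodo-2-{2-[(4aS,8aS)-2,5,5,8a-tetramethyl-3,4,4a,5,6,7,8,8a-octahydronaphthalen-1-yl]ethyl}pent-2-en-4-yn-1-ol | CC1=C(CC/C(=C\C#CI)CO)[C@@]2(C)CCCC(C)(C)[C@@H]2CC1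
F6 | step 14 | (2E,4Z)-5-iodo-2-{2-[(4aS,8aS)-2,5,5,8a-tetramethyl-3,4,4a,5,6,7,8,8a-octahydronaphthalen-1-yl]ethyl}penta-2,4-dien-1-ol | CC1=C(CC/C(=C\C=C/I)CO)[C@@]2(C)CCCC(C)(C)[C@@H]2CC1
F7 | step 14 | 4-(tributylstannyl)furan-2(5H)-one | CCCC[Sn](CCCC)(CCCC)C1=CC(=O)OC1
F8 | step 8 | trimethylsilyl (2E)-2-(2-iodoethyl)-5-[tri(propan-2-yl)silyl]pent-2-en-4-ynoate | C[Si](C)(C)OC(=O)/C(CCI)=C/C#C[Si](C(C)C)(C(C)C)C(C)C
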